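**Strategy.** The enamide C–N bond is cut first, then the carbocycle between C5 and C6 (ring numbering: C1 ketone, C2 nitrogen-bearing, C3 vinylic CH, C4 quaternary carbinol, C5 carbinol, C6 methylene). Because C1(=O)–C6H2–C5(OH) is an aldol unit beside the oxygenated quaternary C4, a Ferrier carbocyclisation of a 2-C-branched glucoside closes the six-membered ring, forms C5–C6 and sets C5 in one operation; C4 and all six ring carbons come from the sugar. The precursor is a methyl 6-deoxyhex-5-enopyranoside with an exocyclic enol ether, a free tertiary 2-OH, an axial silyloxypentyl branch, and benzoates on O3 (later the E1cB leaving group) and O4 (later the enol triflate oxygen).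

Key step: step 9

**Remarks**
- Compound 1 is the commercial benzylidene acetal of methyl α-D-glucopyranoside. From step 9 on, ring atoms carry the target numbering given above.
- O3 is carried through the key step as a benzoate, not an ether, so that its later loss outpaces loss of the C5 acetonide oxygen.
- Assumption: (+)-(NMI)2ZrCl2 [(+)-bis(1-neomenthylindenyl)zirconium dichloride] is taken as the catalyst enantiomer that converts R–CH2CH=CH2 into the (2S)-2-methylalkylalane; if the sign convention is the reverse, its antipode is used in steps 13 and 14.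

**Route**

Step 1
Reactants: 1 methyl 4,6-O-[(R)-benzylidene]-α-D-glucopyranoside
Product: 2 methyl 3-O-benzyl-4,6-O-[(R)-benzylidene]-α-D-glucopyranoside
Conditions: NaH (2.2 equiv), THF, rt; CuCl2 (1.1 equiv); BnBr (1.2 equiv), Bu4NI (cat.), reflux; aq. NH3/NH4Cl work-up
Reagents that add atoms: benzyl bromide, BrCc1ccccc1
Why: Williamson etherification of the copper(II) chelate of the 2,3-diolate, a template known to direct alkyl halides to O3 of this acetal (the free dianion reacts at O2); no stereocentre is touched and any 2-O isomer is separable.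

Step 2
Reactants: 2 methyl 3-O-benzyl-4,6-O-[(R)-benzylidene]-α-D-glucopyranoside
Product: 3 methyl 3-O-benzyl-4,6-O-[(R)-benzylidene]-α-D-arabino-hexopyranosid-2-ulose
Conditions: Dess–Martin periodinane, NaHCO3, CH2Cl2, rt; product dried azeotropically with toluene
Reagents that add atoms: none
Why: Dess–Martin oxidation of the only free hydroxyl under neutral conditions, which leave both acetals and the benzyl ether intact and do not epimerise C3; drying is needed because the ulose hydrates readily.

Step 3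
Reactants: 4 5-bromopentan-1-ol
Product: 5 (5-bromopentyloxy)triisopropylsilane
Conditions: TIPSCl, imidazole, CH2Cl2, 0 °C to rt
Reagents that add atoms: triisopropylsilyl chloride, CC(C)[Si](Cl)(C(C)C)C(C)C
Why: Silylation of a primary alcohol under conditions too mild for cyclisation to tetrahydropyran; TIPS is chosen because it survives Grignard formation, aqueous Hg(II) and DBU.

Step 4
Reactants: 3 methyl 3-O-benzyl-4,6-O-[(R)-benzylidene]-α-D-arabino-hexopyranosid-2-ulose; 5 (5-bromopentyloxy)triisopropylsilane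
Product: 7 methyl 3-O-benzyl-4,6-O-[(R)-benzylidene]-2-C-[5-(triisopropylsilyloxy)pentyl]-α-D-glucopyranoside, via Grignard reagent 6 (not isolated)
Conditions: Mg (activated with 1,2-dibromoethane), THF, 40 °C; then 3, THF, −78 to −20 °C; aq. NH4Cl
Reagents that add atoms: none
Why: Grignard 1,2-addition in which the nucleophile should approach C2 axially on the β-face, anti to the axial anomeric C1–OMe bond (the equatorial path runs gauche to that oxygen), as known for methyl-metal additions to α-glycosid-2-uloses; this places the branch axial and the tertiary hydroxyl equatorial (gluco) and sets target C4.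

Step 5
Reactants: 7 methyl 3-O-benzyl-4,6-O-[(R)-benzylidene]-2-C-[5-(triisopropylsilyloxy)pentyl]-α-D-glucopyranoside
Product: 8 methyl 2-C-[5-(triisopropylsilyloxy)pentyl]-α-D-glucopyranoside
Conditions: H2 (1 atm), Pd(OH)2/C, EtOAc–MeOH, rt
Reagents that add atoms: none
Why: Catalytic hydrogenolysis removes the benzyl ether and the benzylidene acetal together (both only masked O3, O4 and O6 during the organometallic step), while glycoside, tertiary alcohol and silyl ether are inert.

Step 6
Reactants: 8 methyl 2-C-[5-(triisopropylsilyloxy)pentyl]-α-D-glucopyranoside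
Product: 9 methyl 6-deoxy-6-iodo-2-C-[5-(triisopropylsilyloxy)pentyl]-α-D-glucopyranoside
Conditions: PPh3, I2, imidazole, THF, rt to 50 °C
Reagents that add atoms: iodine, II
Why: Garegg–Samuelsson (Appel-type) iodination, selective for the primary 6-OH because only its alkoxyphosphonium ion is displaced by iodide in an SN2 step under these conditions.

Step 7
Reactants: 9 methyl 6-deoxy-6-iodo-2-C-[5-(triisopropylsilyloxy)pentyl]-α-D-glucopyranoside
Product: 10 methyl 3,4-di-O-benzoyl-6-deoxy-6-iodo-2-C-[5-(triisopropylsilyloxy)pentyl]-α-D-glucopyranoside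
Conditions: BzCl (3 equiv), pyridine, DMAP (cat.), 0 °C to rt (40 °C if O3 is slow)
Reagents that add atoms: benzoyl chloride, O=C(Cl)c1ccccc1
Why: DMAP-catalysed acylation of the two secondary hydroxyls, the tertiary 2-OH being unreactive under these conditions; the O3 benzoate is the later leaving group and the O4 benzoate the later enol oxygen.

Step 8
Reactants: 10 methyl 3,4-di-O-benzoyl-6-deoxy-6-iodo-2-C-[5-(triisopropylsilyloxy)pentyl]-α-D-glucopyranoside
Product: 11 methyl 3,4-di-O-benzoyl-6-deoxy-2-C-[5-(triisopropylsilyloxy)pentyl]-α-D-xylo-hex-5-enopyranoside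
Conditions: DBU (3 equiv), THF, reflux
Reagents that add atoms: none
Why: E2 dehydroiodination across C5–C6 gives the exocyclic enol ether; with O3 acylated no 3,6-anhydro ring can form, and benzoates tolerate DBU in an aprotic solvent.

Step 9
Reactants: 11 methyl 3,4-di-O-benzoyl-6-deoxy-2-C-[5-(triisopropylsilyloxy)pentyl]-α-D-xylo-hex-5-enopyranoside
Product: 13 (2S,3S,4S,5S)-2,3-bis(benzoyloxy)-4,5-dihydroxy-4-[5-(triisopropylsilyloxy)pentyl]cyclohexan-1-one, via mercurio keto-aldehyde 12 (not isolated)
Conditions: Hg(OCOCF3)2 (10 mol %), acetone–H2O (4:1), rt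
Reagents that add atoms: water, O
Why: Hg(II) adds to the electron-rich exocyclic enol ether (oxymercuration, mercury on sugar C6, water on C5), the hemiketal opens, the anomeric hemiacetal loses methanol to give the α-mercurio ketone–aldehyde 12, and this adds to the aldehyde as an enolate equivalent with release of Hg(II) for turnover. The closest known reaction is the Ferrier carbocyclisation of 6-deoxyhex-5-enopyranosides to 5-hydroxycyclohexanones, applied here to a 2-C-branched, ester-protected substrate. The six-membered ring is closed by a 6-(enolexo)-exo-trig aldol addition that forms the C5–C6 bond (sugar C1–C6). The one new stereocentre, C5, is under substrate control: in the chair-like transition state the two benzoyloxy groups and the tertiary hydroxyl stay equatorial and the aldehyde oxygen is axial, hence trans to the C3 benzoyloxy group and cis to the C4 hydroxyl, the usual outcome in the gluco series. The step needs only this diastereoselectivity, which the axial C4 branch should support because an axial aldehyde oxygen points away from it, and chemoselectivity is secured because the enol ether is the only π-nucleophile and neutral aqueous acetone at rt does not eliminate the β-benzoate or the new hydroxyl.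

Step 10
Reactants: 13 (2S,3S,4S,5S)-2,3-bis(benzoyloxy)-4,5-dihydroxy-4-[5-(triisopropylsilyloxy)pentyl]cyclohexan-1-one
Product: 14 (2S,3S,4S,5S)-2,3-bis(benzoyloxy)-4,5-(isopropylidenedioxy)-4-[5-(triisopropylsilyloxy)pentyl]cyclohexan-1-one
Conditions: 2-methoxypropene, PPTS (cat.), CH2Cl2, 0 °C to rt
Reagents that add atoms: 2-methoxypropene, COC(C)=C
Why: Acid-catalysed ketalisation, possible only on the cis-4,5-diol; it blocks retro-aldol opening at C5–C6 and makes the C5 oxygen a poor (alkoxide) leaving group, while catalytic PPTS neither dehydrates the aldol nor cleaves the TIPS ether.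

Step 11
Reactants: 14 (2S,3S,4S,5S)-2,3-bis(benzoyloxy)-4,5-(isopropylidenedioxy)-4-[5-(triisopropylsilyloxy)pentyl]cyclohexan-1-one
Product: 16 (4R,5S)-2-hydroxy-4,5-(isopropylidenedioxy)-4-[5-(triisopropylsilyloxy)pentyl]cyclohex-2-en-1-one, via enol benzoate 15 (not isolated)
Conditions: DBU (2.2 equiv), CH2Cl2, 0 °C; then MeOH, 0 °C; pH 5 buffer work-up
Reagents that add atoms: none
Why: E1cB elimination in which C2–H, acidified by the ketone and the acyloxy group, is removed and the C3 benzoate (a carboxylate) leaves much faster than the acetonide oxygen at C5 could, followed by DBU-catalysed methanolysis of the activated enol ester to the diosphenol, whose anion resists further enolisation toward C6; C4 and C5 are untouched.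

Step 12
Reactants: 16 (4R,5S)-2-hydroxy-4,5-(isopropylidenedioxy)-4-[5-(triisopropylsilyloxy)pentyl]cyclohex-2-en-1-one
Product: 17 (4R,5S)-4,5-(isopropylidenedioxy)-1-oxo-4-[5-(triisopropylsilyloxy)pentyl]cyclohex-2-en-2-yl trifluoromethanesulfonate
Conditions: Tf2O, pyridine, CH2Cl2, −78 to −20 °C
Reagents that add atoms: trifluoromethanesulfonic anhydride, O=S(=O)(OS(=O)(=O)C(F)(F)F)C(F)(F)F
Why: O-sulfonylation of the acidic enol hydroxyl of a diosphenol, the standard route to 2-triflyloxy enones; the C2=C3 position is fixed by the way 16 is made and low temperature prevents tautomer equilibration through the 1,2-dione.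

Step 13
Reactants: 18 4-methylpent-1-ene
Product: 20 (4S)-4,6-dimethylhept-1-ene, via alkylalane 19 (not isolated)
Conditions: Me3Al (2 equiv), (+)-(NMI)2ZrCl2 (4 mol %), MAO (cat.), CH2Cl2, 0 °C to rt; volatiles removed; Zn(OTf)2 (1 equiv), DMF, 70 °C; vinyl bromide (excess), Pd(DPEphos)Cl2 (3 mol %), DIBAL-H (6 mol %), DMF, rt
Reagents that add atoms: trimethylaluminium, C[Al](C)C; vinyl bromide, C=CBr
Why: Zirconium-catalysed asymmetric carboalumination (ZACA) adds Me–Al across the terminal alkene with catalyst-controlled facial selectivity (new methyl-bearing centre, S), and the primary alkylalane is then vinylated by zinc-promoted Negishi-type Pd cross-coupling, which does not involve the stereocentre.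

Step 14
Reactants: 20 (4S)-4,6-dimethylhept-1-ene
Product: 22 (2S,4S)-2,4,6-trimethylheptan-1-ol, via alkylalane 21 (not isolated)
Conditions: Me3Al (2 equiv), (+)-(NMI)2ZrCl2 (4 mol %), MAO (cat.), CH2Cl2, 0 °C to rt; then O2, −20 °C to rt; aqueous work-up; chromatographic removal of the anti diastereomer
Reagents that add atoms: trimethylaluminium, C[Al](C)C; dioxygen, O=O
Why: A second ZACA reaction with the same catalyst enantiomer should set the second methyl-bearing centre syn to the first (catalyst control; two selective events in series enrich the major diastereomer in one enantiomer), and O2 oxidises the C–Al bond to the primary alcohol without touching either centre.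

Step 15
Reactants: 22 (2S,4S)-2,4,6-trimethylheptan-1-ol
Product: 23 (2S,4S)-2,4,6-trimethylheptanal
Conditions: Dess–Martin periodinane, NaHCO3, CH2Cl2, 0 °C to rt; used crude
Reagents that add atoms: none
Why: Dess–Martin oxidation under buffered, non-basic conditions gives the α-branched aldehyde without epimerisation, and immediate use avoids enolisation on storage.

Step 16
Reactants: 23 (2S,4S)-2,4,6-trimethylheptanal
Product: 24 (2E,4S,6S)-4,6,8-trimethylnon-2-enamide
Conditions: diethyl (2-amino-2-oxoethyl)phosphonate, LiCl, DBU, MeCN, 0 °C to rt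
Reagents that add atoms: diethyl (2-amino-2-oxoethyl)phosphonate, CCOP(=O)(CC(N)=O)OCC
Why: Horner–Wadsworth–Emmons olefination with a stabilised phosphonate gives the E-alkene under thermodynamic control, and the mild Masamune–Roush conditions should leave the α-stereocentre of the aldehyde intact.

Step 17
Reactants: 17 (4R,5S)-4,5-(isopropylidenedioxy)-1-oxo-4-[5-(triisopropylsilyloxy)pentyl]cyclohex-2-en-2-yl trifluoromethanesulfonate; 24 (2E,4S,6S)-4,6,8-trimethylnon-2-enamide
Product: 25 (2E,4S,6S)-N-[(4R,5S)-4,5-(isopropylidenedioxy)-1-oxo-4-[5-(triisopropylsilyloxy)pentyl]cyclohex-2-en-2-yl]-4,6,8-trimethylnon-2-enamide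
Conditions: Pd2(dba)3 (2.5 mol %), Xantphos (7.5 mol %), Cs2CO3 (1.4 equiv), 1,4-dioxane, 50 °C
Reagents that add atoms: none
Why: Palladium-catalysed amidation of an alkenyl triflate (Buchwald–Hartwig type): oxidative addition into the electron-poor α-keto alkenyl triflate is easy, the wide-bite-angle ligand promotes C–N reductive elimination with primary amides, and the mild carbonate base at 50 °C should limit β-elimination at C5; no stereocentre is involved.

Step 18
Reactants: 25 (2E,4S,6S)-N-[(4R,5S)-4,5-(isopropylidenedioxy)-1-oxo-4-[5-(triisopropylsilyloxy)pentyl]cyclohex-2-en-2-yl]-4,6,8-trimethylnon-2-enamide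
Product: 26 (2E,4S,6S)-N-[(4R,5S)-4-(5-hydroxypentyl)-4,5-(isopropylidenedioxy)-1-oxocyclohex-2-en-2-yl]-4,6,8-trimethylnon-2-enamide
Conditions: HF·pyridine, pyridine, THF, 0 °C to rt
Reagents that add atoms: none
Why: Fluoride-driven desilylation of the primary TIPS ether; buffered HF·pyridine is not basic enough to trigger β-elimination at C5 and not acidic enough to cleave the acetonide.

Step 19
Reactants: 26 (2E,4S,6S)-N-[(4R,5S)-4-(5-hydroxypentyl)-4,5-(isopropylidenedioxy)-1-oxocyclohex-2-en-2-yl]-4,6,8-trimethylnon-2-enamide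
Product: 27 5-[(4R,5S)-4,5-(isopropylidenedioxy)-1-oxo-2-{[(2E,4S,6S)-4,6,8-trimethylnon-2-enoyl]amino}cyclohex-2-en-4-yl]pentanoic acid
Conditions: TEMPO (0.2 equiv), PhI(OAc)2 (2.5 equiv), MeCN–H2O (1:1), 0 °C to rt
Reagents that add atoms: water, O
Why: Oxoammonium-catalysed (TEMPO/PhI(OAc)2) oxidation of the only free alcohol through the aldehyde hydrate to the carboxylic acid; the diol is masked and the electron-poor enone and enamide should be inert.

Step 20
Reactants: 27 5-[(4R,5S)-4,5-(isopropylidenedioxy)-1-oxo-2-{[(2E,4S,6S)-4,6,8-trimethylnon-2-enoyl]amino}cyclohex-2-en-4-yl]pentanoic acid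
Product: 28 salternamide E, 5-[(1R,6S)-1,6-dihydroxy-4-oxo-3-{[(2E,4S,6S)-4,6,8-trimethylnon-2-enoyl]amino}cyclohex-2-en-1-yl]pentanoic acid
Conditions: AcOH–H2O (4:1), 35–40 °C
Reagents that add atoms: none
Why: Acid-catalysed hydrolysis of the cis-fused acetonide under conditions mild enough to avoid ionisation of the tertiary allylic C4–OH and dehydration of the β-hydroxy ketone; the ring C–O bonds at C4 and C5 are not broken, so both centres are retained.

**Compound list**

1 | methyl 4,6-O-[(R)-benzylidene]-α-D-glucopyranoside | CO[C@H]1O[C@@H]2CO[C@@H](c3ccccc3)O[C@H]2[C@H](O)[C@H]1O | starting material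
2 | methyl 3-O-benzyl-4,6-O-[(R)-benzylidene]-α-D-glucopyranoside | CO[C@H]1O[C@@H]2CO[C@@H](c3ccccc3)O[C@H]2[C@H](OCc4ccccc4)[C@H]1O | intermediate
3 | methyl 3-O-benzyl-4,6-O-[(R)-benzylidene]-α-D-arabino-hexopyranosid-2-ulose | CO[C@H]1O[C@@H]2CO[C@@H](c3ccccc3)O[C@H]2[C@H](OCc4ccccc4)C1=O | intermediate
4 | 5-bromopentan-1-ol | OCCCCCBr | starting material
5 | (5-bromopentyloxy)triisopropylsilane | BrCCCCCO[Si](C(C)C)(C(C)C)C(C)C | intermediate
6 | [5-(triisopropylsilyloxy)pentyl]magnesium bromide | Br[Mg]CCCCCO[Si](C(C)C)(C(C)C)C(C)C | intermediate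
7 | methyl 3-O-benzyl-4,6-O-[(R)-benzylidene]-2-C-[5-(triisopropylsilyloxy)pentyl]-α-D-glucopyranoside (branch axial, tertiary OH equatorial) | CO[C@H]1O[C@@H]2CO[C@@H](c3ccccc3)O[C@H]2[C@H](OCc4ccccc4)[C@]1(O)CCCCCO[Si](C(C)C)(C(C)C)C(C)C | intermediate
8 | methyl 2-C-[5-(triisopropylsilyloxy)pentyl]-α-D-glucopyranoside | CO[C@H]1O[C@H](CO)[C@@H](O)[C@H](O)[C@]1(O)CCCCCO[Si](C(C)C)(C(C)C)C(C)C | intermediate
9 | methyl 6-deoxy-6-iodo-2-C-[5-(triisopropylsilyloxy)pentyl]-α-D-glucopyranoside | CO[C@H]1O[C@H](CI)[C@@H](O)[C@H](O)[C@]1(O)CCCCCO[Si](C(C)C)(C(C)C)C(C)C | intermediate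
10 | methyl 3,4-di-O-benzoyl-6-deoxy-6-iodo-2-C-[5-(triisopropylsilyloxy)pentyl]-α-D-glucopyranoside | CO[C@H]1O[C@H](CI)[C@@H](OC(=O)c2ccccc2)[C@H](OC(=O)c3ccccc3)[C@]1(O)CCCCCO[Si](C(C)C)(C(C)C)C(C)C | intermediate
11 | methyl 3,4-di-O-benzoyl-6-deoxy-2-C-[5-(triisopropylsilyloxy)pentyl]-α-D-xylo-hex-5-enopyranoside | CO[C@H]1OC(=C)[C@@H](OC(=O)c2ccccc2)[C@H](OC(=O)c3ccccc3)[C@]1(O)CCCCCO[Si](C(C)C)(C(C)C)C(C)C | intermediate
12 | 3,4-di-O-benzoyl-6-deoxy-6-(trifluoroacetoxymercurio)-2-C-[5-(triisopropylsilyloxy)pentyl]-D-xylo-hexos-5-ulose (open chain) | O=C[C@@](O)(CCCCCO[Si](C(C)C)(C(C)C)C(C)C)[C@@H](OC(=O)c1ccccc1)[C@H](OC(=O)c1ccccc1)C(=O)C[Hg]OC(=O)C(F)(F)F | intermediate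
13 | (2S,3S,4S,5S)-2,3-bis(benzoyloxy)-4,5-dihydroxy-4-[5-(triisopropylsilyloxy)pentyl]cyclohexan-1-one (4-OH and 5-OH cis, both trans to 3-OBz) | O[C@H]1CC(=O)[C@@H](OC(=O)c2ccccc2)[C@H](OC(=O)c3ccccc3)[C@]1(O)CCCCCO[Si](C(C)C)(C(C)C)C(C)C | intermediate
14 | (2S,3S,4S,5S)-2,3-bis(benzoyloxy)-4,5-(isopropylidenedioxy)-4-[5-(triisopropylsilyloxy)pentyl]cyclohexan-1-one | CC1(C)O[C@H]2CC(=O)[C@@H](OC(=O)c3ccccc3)[C@H](OC(=O)c4ccccc4)[C@@]2(CCCCCO[Si](C(C)C)(C(C)C)C(C)C)O1 | intermediate
15 | (4R,5S)-4,5-(isopropylidenedioxy)-1-oxo-4-[5-(triisopropylsilyloxy)pentyl]cyclohex-2-en-2-yl benzoate | CC1(C)O[C@H]2CC(=O)C(OC(=O)c3ccccc3)=C[C@@]2(CCCCCO[Si](C(C)C)(C(C)C)C(C)C)O1 | intermediate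
16 | (4R,5S)-2-hydroxy-4,5-(isopropylidenedioxy)-4-[5-(triisopropylsilyloxy)pentyl]cyclohex-2-en-1-one | CC1(C)O[C@H]2CC(=O)C(O)=C[C@@]2(CCCCCO[Si](C(C)C)(C(C)C)C(C)C)O1 | intermediate
17 | (4R,5S)-4,5-(isopropylidenedioxy)-1-oxo-4-[5-(triisopropylsilyloxy)pentyl]cyclohex-2-en-2-yl trifluoromethanesulfonate | CC1(C)O[C@H]2CC(=O)C(OS(=O)(=O)C(F)(F)F)=C[C@@]2(CCCCCO[Si](C(C)C)(C(C)C)C(C)C)O1 | intermediate
18 | 4-methylpent-1-ene | C=CCC(C)C | starting material
19 | dimethyl[(2S)-2,4-dimethylpentyl]alumane | C[Al](C)C[C@@H](C)CC(C)C | intermediate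
20 | (4S)-4,6-dimethylhept-1-ene | C=CC[C@@H](C)CC(C)C | intermediate
21 | dimethyl[(2S,4S)-2,4,6-trimethylheptyl]alumane | C[Al](C)C[C@@H](C)C[C@@H](C)CC(C)C | intermediate
22 | (2S,4S)-2,4,6-trimethylheptan-1-ol | OC[C@@H](C)C[C@@H](C)CC(C)C | intermediate
23 | (2S,4S)-2,4,6-trimethylheptanal | O=C[C@@H](C)C[C@@H](C)CC(C)C | intermediate
24 | (2E,4S,6S)-4,6,8-trimethylnon-2-enamide | NC(=O)/C=C/[C@@H](C)C[C@@H](C)CC(C)C | intermediate
25 | (2E,4S,6S)-N-[(4R,5S)-4,5-(isopropylidenedioxy)-1-oxo-4-[5-(triisopropylsilyloxy)pentyl]cyclohex-2-en-2-yl]-4,6,8-trimethylnon-2-enamide | CC(C)C[C@H](C)C[C@H](C)/C=C/C(=O)NC1=C[C@@]2(CCCCCO[Si](C(C)C)(C(C)C)C(C)C)OC(C)(C)O[C@H]2CC1=O | intermediate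
26 | (2E,4S,6S)-N-[(4R,5S)-4-(5-hydroxypentyl)-4,5-(isopropylidenedioxy)-1-oxocyclohex-2-en-2-yl]-4,6,8-trimethylnon-2-enamide | CC(C)C[C@H](C)C[C@H](C)/C=C/C(=O)NC1=C[C@@]2(CCCCCO)OC(C)(C)O[C@H]2CC1=O | intermediate
27 | 5-[(4R,5S)-4,5-(isopropylidenedioxy)-1-oxo-2-{[(2E,4S,6S)-4,6,8-trimethylnon-2-enoyl]amino}cyclohex-2-en-4-yl]pentanoic acid | CC(C)C[C@H](C)C[C@H](C)/C=C/C(=O)NC1=C[C@@]2(CCCCC(=O)O)OC(C)(C)O[C@H]2CC1=O | intermediate
28 | salternamide E, 5-[(1R,6S)-1,6-dihydroxy-4-oxo-3-{[(2E,4S,6S)-4,6,8-trimethylnon-2-enoyl]amino}cyclohex-2-en-1-yl]pentanoic acid | CC(C)C[C@H](C)C[C@H](C)/C=C/C(=O)NC1=C[C@](O)(CCCCC(=O)O)[C@@H](O)CC1=O | target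

**Step count and risk**

Total: 20 steps. Longest linear sequence: 15 steps from 1 to 28 (steps 1, 2, 4–12, 17–20); the silyl bromide (step 3) and the side-chain amide (steps 13–16) are made in parallel.

Step 9 (key step). The aldol closure may lose facial control, because the aldehyde sits on a quaternary carbon whose free hydroxyl can bind mercury, and the aldol may dehydrate during a slow reaction. The fallback separates ring opening from ring closure. It sets out from 11: dilute aqueous acid (TFA–H2O–MeCN, 0 °C) hydrolyses the enol ether and glycoside to the open-chain 3,4-di-O-benzoyl-6-deoxy-2-C-[5-(triisopropylsilyloxy)pentyl]-D-xylo-hexos-5-ulose F1. An amine-catalysed intramolecular enamine aldol reaction (L- or D-proline, DMSO, rt, 6-enolexo) then closes C5–C6 under catalyst control and comes back to the route at 13.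

Step 17. C–N bond formation with the weakly nucleophilic conjugated primary amide may be slow, while the carbonate base opens the acetonide by β-elimination at C5 or hydrolyses the triflate. The fallback sets out from 17 (and from aldehyde 23 for the side chain) and builds the amide by N-acylation. Triflate 17 is coupled under the same palladium catalysis, at lower temperature, with the more reactive tert-butyl carbamate to give tert-butyl N-[(4R,5S)-4,5-(isopropylidenedioxy)-1-oxo-4-[5-(triisopropylsilyloxy)pentyl]cyclohex-2-en-2-yl]carbamate F2. Aldehyde 23 is converted by Horner–Wadsworth–Emmons reaction with the dianion of diethylphosphonoacetic acid into (2E,4S,6S)-4,6,8-trimethylnon-2-enoic acid F3, and oxalyl chloride gives (2E,4S,6S)-4,6,8-trimethylnon-2-enoyl chloride F4. Deprotonation of F2 (LiHMDS, THF, −78 °C) and acylation with F4 gives tert-butyl N-[(2E,4S,6S)-4,6,8-trimethylnon-2-enoyl]-N-[(4R,5S)-4,5-(isopropylidenedioxy)-1-oxo-4-[5-(triisopropylsilyloxy)pentyl]cyclohex-2-en-2-yl]carbamate F5. Selective removal of the Boc group from the imide nitrogen (Mg(ClO4)2, MeCN) comes back to the route at 25.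

Step 4. The basic Grignard reagent may enolise the ulose toward C3 (with β-elimination of the C4 oxygen), reduce it by β-hydride transfer, or discriminate the two faces poorly. The fallback sets out from 3 and makes the C–C bond by SN2 at a primary carbon instead. Corey–Chaykovsky reaction with dimethylsulfonium methylide (Me3S+ I−, n-BuLi, THF, −10 °C), which adds kinetically along the axial path, gives the spiro-epoxide methyl 2,2′-anhydro-3-O-benzyl-4,6-O-[(R)-benzylidene]-2-C-(hydroxymethyl)-α-D-glucopyranoside F6; the sulfoxonium ylide offers the complementary facial mode if needed. Copper-catalysed opening of F6 at its CH2 terminus with the Grignard reagent of (4-bromobutoxy)triisopropylsilane F7 (from 4-bromobutan-1-ol as in step 3) comes back to the route at 7.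

**Further compounds**

F1 | step 9 | 3,4-di-O-benzoyl-6-deoxy-2-C-[5-(triisopropylsilyloxy)pentyl]-D-xylo-hexos-5-ulose (open chain) | O=C[C@@](O)(CCCCCO[Si](C(C)C)(C(C)C)C(C)C)[C@@H](OC(=O)c1ccccc1)[C@H](OC(=O)c1ccccc1)C(C)=O
F2 | step 17 | tert-butyl N-[(4R,5S)-4,5-(isopropylidenedioxy)-1-oxo-4-[5-(triisopropylsilyloxy)pentyl]cyclohex-2-en-2-yl]carbamate | CC(C)(C)OC(=O)NC1=C[C@@]2(CCCCCO[Si](C(C)C)(C(C)C)C(C)C)OC(C)(C)O[C@H]2CC1=O
F3 | step 17 | (2E,4S,6S)-4,6,8-trimethylnon-2-enoic acid | OC(=O)/C=C/[C@@H](C)C[C@@H](C)CC(C)C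
F4 | step 17 | (2E,4S,6S)-4,6,8-trimethylnon-2-enoyl chloride | ClC(=O)/C=C/[C@@H](C)C[C@@H](C)CC(C)C
F5 | step 17 | tert-butyl N-[(2E,4S,6S)-4,6,8-trimethylnon-2-enoyl]-N-[(4R,5S)-4,5-(isopropylidenedioxy)-1-oxo-4-[5-(triisopropylsilyloxy)pentyl]cyclohex-2-en-2-yl]carbamate | CC(C)C[C@H](C)C[C@H](C)/C=C/C(=O)N(C(=O)OC(C)(C)C)C1=C[C@@]2(CCCCCO[Si](C(C)C)(C(C)C)C(C)C)OC(C)(C)O[C@H]2CC1=O
F6 | step 4 | methyl 2,2′-anhydro-3-O-benzyl-4,6-O-[(R)-benzylidene]-2-C-(hydroxymethyl)-α-D-glucopyranoside | CO[C@H]1O[C@@H]2CO[C@@H](c3ccccc3)O[C@H]2[C@H](OCc4ccccc4)[C@]15CO5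
F7 | step 4 | (4-bromobutoxy)triisopropylsilane | BrCCCCO[Si](C(C)C)(C(C)C)C(C)C
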